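The west run is the neighbour to start from, since the north run has the same charge of J, 0.500 M. You asked for a quick number on the north run, and here is how I would get it.

| flask | J | L | G | X | time |
|---|---|---|---|---|---|
| west | 0.500 M | 1.00 M | 0.00250 M |  |  |
| south-west | 0.300 M | 0.800 M | 0.00250 M |  |  |
| south | 0.500 M | 1.00 M | 0.00250 M | 0.250 M |  |
| east | 1.50 M | 1.00 M | 0.00250 M |  |  |
| north | 0.500 M | 3.00 M | 0.00500 M |  | 35 min |

| run | time / min | [X] / M |
|---|---|---|
| west run | 2.7 | 0.034 |
| west run | 8.1 | 0.107 |
| west run | 15 | 0.191 |
| west run | 24 | 0.266 |
| west run | 35 | 0.341 |
| south-west run | 2.7 | 0.032 |
| south-west run | 8.1 | 0.076 |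
| south-west run | 15 | 0.122 |
| south-west run | 24 | 0.162 |
| south-west run | 35 | 0.203 |
| south run | 2.7 | 0.289 |
| south run | 8.1 | 0.356 |
| south run | 15 | 0.451 |
| south run | 24 | 0.507 |
| south run | 35 | 0.596 |
| east run | 2.7 | 0.086 |
| east run | 8.1 | 0.240 |
| east run | 15 | 0.402 |
| east run | 24 | 0.590 |
| east run | 35 | 0.735 |

(scatter of a reading: 0.007 M)

- Overall: J + L -> X, with G as catalyst.
- Constant volume, constant temperature.
- The analysis sees a species whether free or bound.
- "The second partner" is L.
- An order is taken over about fifteen percent of the charge, up and down.

- order of the initial rate in [L], near the charge of the west run, the rate being that where two percent of its J are X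
- order of the initial rate in [J], near the charge of the west run, the rate being that where two percent of its J are X (one fixed amount of X, the same in the runs compared)
- the south-west run starts with 0.200 M less of J and of L than the west run, and with no X. Compared where both hold the same amount of J, once fifteen percent of what the south-west run was charged with has turned into X, is the south-west run faster, slower or alike (within a tenth)?
- X in the north run at 35 min, as a share of the J charged
- which of these the readings show (nothing beyond the main steps / the catalyst rests as a dimer / two substrates go astray together / the substrate pairs with itself / the two partners rest in a complex / the second partner is lost in pairs)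

1. The west run has 31.8 % of its J left at 35 min, which gives 0.0327 min⁻¹. That is the fraction-left constant: the natural log of one over the fraction of J left, divided by the time. The west run at 15 min reads 0.0321 min⁻¹, and the south-west run at 35 min reads 0.0323 min⁻¹, so I carry it as steady.

2. By 8.1 min the east run has made 2.24 times the X of the west run, from 3.00 times the J. The order in J reads 0.735.

3. Now take the east run between 24 min and 35 min against the west run over its first 8.1 min. At mid-stretch the east run holds 1.88 times the J and 0.357 times the L, and its rate is 0.998 times the west rate. So the order in L reads 0.451, with the scatter of the readings on it.

4. First round for the north run: I assume the rate is first order in G. Doubled G and tripled L then give 0.107 min⁻¹, so 97.7 % of the J is turned at 35 min.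

5. Second round: J is the limiting reagent of the north run. Putting that answer back, the north run keeps on average 91.9 % of its L charge, and the west run keeps 83.0 % of its own. That gives 0.112 min⁻¹ and 98.0 %, my number.

6. The forecast gives 0.22 for the order in L, 0.87 for the order in J, alike for the south-west run against the west run, 89.5 % for the north run, and for what the readings show: nothing beyond the main steps. Its ground is that “the rate hardly depends on L in that range”. We part there: my order in L is larger, and so is my share for the north run.

The north run gives 97.5 %. Near the charge of the west run, the initial order in L is 0.38 and the initial order in J is 0.77. At equal J the south-west run and the west run come out alike, with a rate ratio of 1.0. The readings show this: the substrate pairs with itself.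

    G + L ⇌ GL, settled at all times (1.680 L mol⁻¹)
    GL + J → X + G (29.76 L mol⁻¹ min⁻¹)
    2 J ⇌ J2, settled at all times (0.7060 L mol⁻¹)

Put back into the fraction-left constant, 97.5 % means 0.105 min⁻¹ for the north run, 3.22 times 0.0327 min⁻¹. On the south run, which starts with 0.250 M of X, 0.0327 min⁻¹ puts the X made at half of the J charged after 21.2 min, and the south run reaches it at 21.6 min.

The numbers in the tables were computed with constants of no real substance; the scatter is artificial.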